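**Retrosynthetic overview**
1. Feature used: in ring A, O1 (on C8a) and C4 (on C4a) sit on adjacent carbons, and the C5 oxygen flanks C4a on its other side. This C8a(O)–C4a(C)–C5(O) pattern is what nucleophile-then-electrophile addition across a 3-alkoxyaryne leaves behind.
2. Endgame: the five phenols are carried as methyl ethers. The four CHO groups (C6, C8, C3', C5') enter last by electrophilic formylation. The C4 isobutyl group is traced back to CH2CO2Me.
3. Key disconnection: O1–C8a and C4–C4a of pyran ring C are cut together. This gives 3,5-dimethoxybenzyne (from silylaryl triflate 8) and the alkoxide of δ-hydroxy enoate 21, which already holds C2 and C3.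
4. Compound 21 comes from an Evans syn-aldol of an isovaleryl imide with 2,4,6-trimethoxybenzaldehyde, followed by a two-carbon Wittig homologation. Compound 8 comes from 3,5-dimethoxyphenol by directed ortho-silylation.
5. Ring order: rings A and B are bought as benzene rings, and ring C is the only ring formed (step 11).

Key step: step 11

Remark: chroman numbering is used (ring A = fused benzene ring, ring B = C2 aryl group, ring C = pyran). The target SMILES is read as (2R,3S,4S), with aryl and isopropyl cis and isopropyl and isobutyl trans.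

**Route**

Step 1
Reactants: 1 3,5-dimethoxyphenol
Product: 2 3,5-dimethoxyphenyl isopropylcarbamate
Conditions: i-PrNCO, Et3N (cat.), CH2Cl2, rt
Reagents that add atoms: isopropyl isocyanate, CC(C)N=C=O
Why: Base-catalysed carbamoylation of the phenol with an isocyanate installs a strong ortho-directing group that mild base can remove later.

Step 2
Reactants: 2 3,5-dimethoxyphenyl isopropylcarbamate
Product: 6 3,5-dimethoxy-2-(trimethylsilyl)phenyl isopropylcarbamate, via N-silyl carbamate 3 (not isolated), via ortho-lithiated carbamate 4 (not isolated), via doubly silylated carbamate 5 (not isolated)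
Conditions: TBSOTf, TMEDA, Et2O, 0 °C → rt; n-BuLi, TMEDA, −78 °C; TMSCl, −78 °C → rt; aq NaHSO4
Reagents that add atoms: chlorotrimethylsilane, C[Si](C)(C)Cl
Why: Directed ortho-metalation, in which transient N-silylation masks the N–H, the carbamate and the neighbouring methoxyl together direct lithiation to the carbon between them (C2 and C6 are equivalent) rather than to C4 between the two weaker methoxyl directors, TMSCl traps the aryllithium, and the acidic work-up frees the N–H.

Step 3
Reactants: 6 3,5-dimethoxy-2-(trimethylsilyl)phenyl isopropylcarbamate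
Product: 8 3,5-dimethoxy-2-(trimethylsilyl)phenyl trifluoromethanesulfonate, via silylphenoxide 7 (not isolated)
Conditions: DBU, Et2NH, MeCN, 40 °C; then PhNTf2, rt
Reagents that add atoms: N-phenylbis(trifluoromethanesulfonimide), O=S(=O)(N(c1ccccc1)S(=O)(=O)C(F)(F)F)C(F)(F)F
Why: E1cB cleavage of the secondary carbamate gives the phenoxide while Et2NH scavenges the isocyanate, and O-triflation in the same flask means the protodesilylation-prone silylphenol is never handled.

Step 4
Reactants: 9 (R)-4-benzyl-2-oxazolidinone; 10 isovaleryl chloride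
Product: 12 (R)-4-benzyl-3-(3-methylbutanoyl)oxazolidin-2-one, via N-lithio oxazolidinone 11 (not isolated)
Conditions: n-BuLi, THF, −78 °C; then 10, −78 → 0 °C
Reagents that add atoms: none
Why: N-acylation of the lithiated oxazolidinone with an acid chloride is the standard way to load the auxiliary and touches no stereocentre.

Step 5
Reactants: 12 (R)-4-benzyl-3-(3-methylbutanoyl)oxazolidin-2-one; 13 2,4,6-trimethoxybenzaldehyde
Product: 16 (R)-4-benzyl-3-[(2R,3R)-3-hydroxy-2-isopropyl-3-(2,4,6-trimethoxyphenyl)propanoyl]oxazolidin-2-one, via Z-boron enolate 14 (not isolated), via boron aldolate 15 (not isolated)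
Conditions: Bu2BOTf, Et3N, CH2Cl2, 0 °C; 13, −78 °C → rt; pH 7 buffer, MeOH, 30% H2O2, 0 °C
Reagents that add atoms: none
Why: Evans syn-aldol, in which soft enolisation gives the Z-enolate, the closed Zimmerman–Traxler chair with dipole-opposed auxiliary and shielding benzyl group makes the (R)-auxiliary deliver the (2R,3R) syn pair (later C3 and C2), and binding of the Lewis-basic aldehyde to boron offsets its low electrophilicity.

Step 6
Reactants: 16 the syn-aldol adduct
Product: 17 (R)-4-benzyl-3-[(2R,3R)-2-isopropyl-3-(triethylsilyloxy)-3-(2,4,6-trimethoxyphenyl)propanoyl]oxazolidin-2-one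
Conditions: TESOTf, 2,6-lutidine, CH2Cl2, −78 → 0 °C
Reagents that add atoms: triethylsilyl trifluoromethanesulfonate, CC[Si](CC)(CC)OS(=O)(=O)C(F)(F)F
Why: O-silylation with a silyl triflate and a hindered base reaches the crowded carbinol at low temperature, keeps the medium non-acidic so the ionisation-prone benzylic C–O bond stays intact, and blocks retro-aldol in the next steps.

Step 7
Reactants: 17 the TES-protected imide
Product: 18 (2S)-3-methyl-2-[(R)-(triethylsilyloxy)(2,4,6-trimethoxyphenyl)methyl]butan-1-ol
Conditions: LiBH4, H2O (1 equiv), Et2O, 0 °C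
Reagents that add atoms: none
Why: Reductive removal of the auxiliary by borohydride attack on the exocyclic imide carbonyl gives the primary alcohol without touching the α-stereocentre (the descriptor changes only through CIP priorities).

Step 8
Reactants: 18 the primary alcohol
Product: 19 (2R)-3-methyl-2-[(R)-(triethylsilyloxy)(2,4,6-trimethoxyphenyl)methyl]butanal
Conditions: Dess–Martin periodinane, pyridine, CH2Cl2, 0 °C → rt
Reagents that add atoms: none
Why: Dess–Martin oxidation buffered with pyridine is neutral and fast, so neither the α-stereocentre nor the acid-labile benzylic silyl ether is put at risk.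

Step 9
Reactants: 19 the aldehyde
Product: 20 methyl (2E,4S,5R)-4-isopropyl-5-(triethylsilyloxy)-5-(2,4,6-trimethoxyphenyl)pent-2-enoate
Conditions: Ph3P=CHCO2Me, toluene, 60 °C
Reagents that add atoms: methyl (triphenylphosphoranylidene)acetate, COC(=O)C=P(c1ccccc1)(c1ccccc1)c1ccccc1
Why: Wittig olefination with a stabilised ylide is E-selective, and its salt-free, weakly basic conditions spare the α-branched aldehyde from epimerisation.

Step 10
Reactants: 20 the TES-protected enoate
Product: 21 methyl (2E,4S,5R)-5-hydroxy-4-isopropyl-5-(2,4,6-trimethoxyphenyl)pent-2-enoate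
Conditions: TBAF, AcOH (1:1), THF, 0 °C → rt
Reagents that add atoms: none
Why: In this fluoride desilylation buffered with acetic acid the released alkoxide is protonated at once, so neither retro-vinylogous aldol cleavage nor acid ionisation of the benzylic alcohol can set in.

Step 11
Reactants: 21 methyl (2E,4S,5R)-5-hydroxy-4-isopropyl-5-(2,4,6-trimethoxyphenyl)pent-2-enoate; 8 3,5-dimethoxy-2-(trimethylsilyl)phenyl trifluoromethanesulfonate
Product: 26 methyl 2-[(2R,3S,4S)-3-isopropyl-5,7-dimethoxy-2-(2,4,6-trimethoxyphenyl)chroman-4-yl]acetate, via sodium alkoxide 22 (not isolated), via 3,5-dimethoxybenzyne 23 (not isolated), via aryl anion 24 (not isolated), via ester enolate 25 (not isolated)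
Conditions: NaH (1.05 equiv), THF, 0 °C, 15 min; then 8 (1.5 equiv), CsF, 18-crown-6, THF (0.02 M), 0 °C → rt; AcOH quench
Reagents that add atoms: none
Why: Proposed new method: NaH first removes the hydroxyl proton of 21 as H2, fluoride then strips the silyl group of 8 so that triflate leaves and aryne 23 forms, alkoxide 22 adds to it (O1–C8a), and the resulting aryl anion 24 adds to the enoate β-carbon (C4–C4a) to give enolate 25, which the acid quench protonates. The closest known reaction type is the aryne O-arylation/intramolecular Michael cascade of phenoxides carrying an enone or enoate arm (xanthene and chroman syntheses); new here are a hindered secondary benzylic alkoxide as nucleophile and an sp3 tether. Ring C closes in the 6-exo-trig mode. C2 and C3 come unchanged from 21 because the C2–O bond is never broken, and C4 is set in a half-chair transition state with the C2 aryl group equatorial and the cis isopropyl group axial, where C3–H lies in the alkene plane (the allylic 1,3-strain minimum, only a modest bias in an E-enoate) and the acrylate carbon takes the pseudoaxial site anti to isopropyl, while the two 3,4-cis arrangements pay either a peri clash with the C5 methoxyl or a syn-diaxial aryl/acrylate contact. The step needs regioselective addition to the aryne, secured by the methoxyl next to the triple bond, which polarises and distorts it so that oxygen attacks the remote carbon and the charge lands beside the methoxyl, and it needs ring closure to outrun protonation of 24, secured by the proton-free alkoxide and by THF in place of acetonitrile. Retro-vinylogous aldol cleavage of 22 is held back by low temperature and a short alkoxide lifetime (aryne release starts at once), and γ-deprotonation by the in-plane C3–H bond, which overlaps poorly with the enoate π system.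

Step 12
Reactants: 26 the chroman-4-ylacetate
Product: 28 1-[(2R,3S,4S)-3-isopropyl-5,7-dimethoxy-2-(2,4,6-trimethoxyphenyl)chroman-4-yl]-2-methylpropan-2-ol, via methyl ketone 27 (not isolated)
Conditions: MeMgBr (4 equiv), THF, 0 °C → rt
Reagents that add atoms: methylmagnesium bromide, C[Mg]Br
Why: In this double Grignard addition to an ester the first adduct collapses to ketone 27, which takes up the second methyl group faster than the ester reacts, and the only enolisable carbon is a CH2, so no stereocentre is endangered.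

Step 13
Reactants: 28 the tertiary alcohol
Product: 29 (2R,3S,4S)-3-isopropyl-5,7-dimethoxy-4-(2-methylallyl)-2-(2,4,6-trimethoxyphenyl)chroman
Conditions: Burgess reagent, toluene, 50 °C
Reagents that add atoms: none
Why: Burgess dehydration (syn elimination of the sulfamate ester) is neutral and so avoids acid opening of C2–O1, should remove one of the six accessible methyl hydrogens rather than a hindered CH2 hydrogen, and needs no regiocontrol because a 2-methylprop-1-enyl isomer would converge in step 14.

Step 14
Reactants: 29 the 2-methylallyl chroman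
Product: 30 (2R,3S,4S)-4-isobutyl-3-isopropyl-5,7-dimethoxy-2-(2,4,6-trimethoxyphenyl)chroman
Conditions: H2 (1 atm), 10% Pd/C, EtOAc, rt
Reagents that add atoms: none
Why: Heterogeneous catalytic hydrogenation of the alkene creates no stereocentre, and the hindered C2–O1 bond of a 2-arylchroman withstands neutral low-pressure conditions, as flavans do.

Step 15
Reactants: 30 the pentamethyl ether
Product: 31 (2R,3S,4S)-2-(3,5-diformyl-2,4,6-trimethoxyphenyl)-4-isobutyl-3-isopropyl-5,7-dimethoxychroman-6,8-dicarbaldehyde
Conditions: Cl2CHOMe, TiCl4 (each in large excess, premixed), CH2Cl2, −78 → 0 °C; ice-water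
Reagents that add atoms: dichloromethyl methyl ether, COC(Cl)Cl; water, O
Why: Rieche formylation (Friedel–Crafts attack on the chloro(methoxy)carbenium ion), for which each free position C6, C8, C3' and C5' lies between two oxygens and para to a third, twofold formylation of phloroglucinol ethers and of 5,7-dimethoxychromans is established, meeting the premixed reagent at −78 °C lets substitution precede Lewis-acid opening of C2–O1, and any methyl ether lost next to a new formyl group only anticipates step 16.

Step 16
Reactants: 31 the tetraaldehyde pentamethyl ether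
Product: 32 sideroxylonal B, (2R,3S,4S)-2-(3,5-diformyl-2,4,6-trihydroxyphenyl)-5,7-dihydroxy-4-isobutyl-3-isopropylchroman-6,8-dicarbaldehyde
Conditions: BCl3 (excess), CH2Cl2, −78 → 0 °C; ice-water
Reagents that add atoms: none
Why: Chelation-assisted Lewis-acid ether cleavage, in which each of the five methoxyl groups is ortho to a formyl group so that BCl3 binds in a six-membered chelate and chloride removes the methyl group by SN2, whereas O1–C2 would have to break at a hindered secondary carbon whose aryl group is now deactivated by two complexed formyl groups, and no stereocentre is touched.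

**Compound list**
1 | 3,5-dimethoxyphenol | COc1cc(O)cc(OC)c1 | starting material
2 | 3,5-dimethoxyphenyl isopropylcarbamate | CC(C)NC(=O)Oc1cc(OC)cc(OC)c1 | intermediate
3 | 3,5-dimethoxyphenyl N-(tert-butyldimethylsilyl)-N-isopropylcarbamate | CC(C)N(C(=O)Oc1cc(OC)cc(OC)c1)[Si](C)(C)C(C)(C)C | intermediate
4 | 2-lithio-3,5-dimethoxyphenyl N-(tert-butyldimethylsilyl)-N-isopropylcarbamate | CC(C)N(C(=O)Oc1cc(OC)cc(OC)c1[Li])[Si](C)(C)C(C)(C)C | intermediate
5 | 3,5-dimethoxy-2-(trimethylsilyl)phenyl N-(tert-butyldimethylsilyl)-N-isopropylcarbamate | CC(C)N(C(=O)Oc1cc(OC)cc(OC)c1[Si](C)(C)C)[Si](C)(C)C(C)(C)C | intermediate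
6 | 3,5-dimethoxy-2-(trimethylsilyl)phenyl isopropylcarbamate | CC(C)NC(=O)Oc1cc(OC)cc(OC)c1[Si](C)(C)C | intermediate
7 | 3,5-dimethoxy-2-(trimethylsilyl)phenol (present as its DBU-H phenoxide) | COc1cc(O)c([Si](C)(C)C)c(OC)c1 | intermediate
8 | 3,5-dimethoxy-2-(trimethylsilyl)phenyl trifluoromethanesulfonate | COc1cc(OC)c([Si](C)(C)C)c(OS(=O)(=O)C(F)(F)F)c1 | intermediate
9 | (R)-4-benzyl-2-oxazolidinone | O=C1OC[C@@H](Cc2ccccc2)N1 | starting material
10 | isovaleryl chloride | CC(C)CC(Cl)=O | starting material
11 | N-lithio-(R)-4-benzyl-2-oxazolidinone | [Li]N1[C@H](Cc2ccccc2)COC1=O | intermediate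
12 | (R)-4-benzyl-3-(3-methylbutanoyl)oxazolidin-2-one | CC(C)CC(=O)N1[C@H](Cc2ccccc2)COC1=O | intermediate
13 | 2,4,6-trimethoxybenzaldehyde | COc1cc(OC)c(C=O)c(OC)c1 | starting material
14 | (Z)-dibutylboron enolate of 12 | CCCCB(CCCC)O/C(=C\C(C)C)N1[C@H](Cc2ccccc2)COC1=O | intermediate
15 | dibutylboron aldolate of 16 | CCCCB(CCCC)O[C@@H](c1c(OC)cc(OC)cc1OC)[C@H](C(=O)N1[C@H](Cc2ccccc2)COC1=O)C(C)C | intermediate
16 | (R)-4-benzyl-3-[(2R,3R)-3-hydroxy-2-isopropyl-3-(2,4,6-trimethoxyphenyl)propanoyl]oxazolidin-2-one | O[C@@H](c1c(OC)cc(OC)cc1OC)[C@H](C(=O)N1[C@H](Cc2ccccc2)COC1=O)C(C)C | intermediate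
17 | (R)-4-benzyl-3-[(2R,3R)-2-isopropyl-3-(triethylsilyloxy)-3-(2,4,6-trimethoxyphenyl)propanoyl]oxazolidin-2-one | CC[Si](CC)(CC)O[C@@H](c1c(OC)cc(OC)cc1OC)[C@H](C(=O)N1[C@H](Cc2ccccc2)COC1=O)C(C)C | intermediate
18 | (2S)-3-methyl-2-[(R)-(triethylsilyloxy)(2,4,6-trimethoxyphenyl)methyl]butan-1-ol | CC[Si](CC)(CC)O[C@@H](c1c(OC)cc(OC)cc1OC)[C@H](CO)C(C)C | intermediate
19 | (2R)-3-methyl-2-[(R)-(triethylsilyloxy)(2,4,6-trimethoxyphenyl)methyl]butanal | CC[Si](CC)(CC)O[C@@H](c1c(OC)cc(OC)cc1OC)[C@H](C=O)C(C)C | intermediate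
20 | methyl (2E,4S,5R)-4-isopropyl-5-(triethylsilyloxy)-5-(2,4,6-trimethoxyphenyl)pent-2-enoate | CC[Si](CC)(CC)O[C@@H](c1c(OC)cc(OC)cc1OC)[C@H](/C=C/C(=O)OC)C(C)C | intermediate
21 | methyl (2E,4S,5R)-5-hydroxy-4-isopropyl-5-(2,4,6-trimethoxyphenyl)pent-2-enoate (syn) | O[C@@H](c1c(OC)cc(OC)cc1OC)[C@H](/C=C/C(=O)OC)C(C)C | intermediate
22 | sodium alkoxide of 21 | [Na+].[O-][C@@H](c1c(OC)cc(OC)cc1OC)[C@H](/C=C/C(=O)OC)C(C)C | intermediate
23 | 3,5-dimethoxybenzyne | COC1=CC(OC)=CC#C1 | intermediate
24 | O-arylated aryl anion (charge on the carbon between O-alkyl and OMe) | COC1=CC(OC)=[C-]C(O[C@@H](c2c(OC)cc(OC)cc2OC)[C@H](/C=C/C(=O)OC)C(C)C)=C1.[Na+] | intermediate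
25 | ester enolate of 26 | COC([O-])=C[C@@H]1c2c(OC)cc(OC)cc2O[C@@H](c2c(OC)cc(OC)cc2OC)[C@H]1C(C)C.[Na+] | intermediate
26 | methyl 2-[(2R,3S,4S)-3-isopropyl-5,7-dimethoxy-2-(2,4,6-trimethoxyphenyl)chroman-4-yl]acetate (2,3-cis, 3,4-trans) | COC(=O)C[C@@H]1c2c(OC)cc(OC)cc2O[C@@H](c2c(OC)cc(OC)cc2OC)[C@H]1C(C)C | intermediate
27 | 1-[(2R,3S,4S)-3-isopropyl-5,7-dimethoxy-2-(2,4,6-trimethoxyphenyl)chroman-4-yl]propan-2-one | CC(=O)C[C@@H]1c2c(OC)cc(OC)cc2O[C@@H](c2c(OC)cc(OC)cc2OC)[C@H]1C(C)C | intermediate
28 | 1-[(2R,3S,4S)-3-isopropyl-5,7-dimethoxy-2-(2,4,6-trimethoxyphenyl)chroman-4-yl]-2-methylpropan-2-ol | CC(C)(O)C[C@@H]1c2c(OC)cc(OC)cc2O[C@@H](c2c(OC)cc(OC)cc2OC)[C@H]1C(C)C | intermediate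
29 | (2R,3S,4S)-3-isopropyl-5,7-dimethoxy-4-(2-methylallyl)-2-(2,4,6-trimethoxyphenyl)chroman | C=C(C)C[C@@H]1c2c(OC)cc(OC)cc2O[C@@H](c2c(OC)cc(OC)cc2OC)[C@H]1C(C)C | intermediate
30 | (2R,3S,4S)-4-isobutyl-3-isopropyl-5,7-dimethoxy-2-(2,4,6-trimethoxyphenyl)chroman | CC(C)C[C@@H]1c2c(OC)cc(OC)cc2O[C@@H](c2c(OC)cc(OC)cc2OC)[C@H]1C(C)C | intermediate
31 | (2R,3S,4S)-2-(3,5-diformyl-2,4,6-trimethoxyphenyl)-4-isobutyl-3-isopropyl-5,7-dimethoxychroman-6,8-dicarbaldehyde | CC(C)C[C@@H]1c2c(OC)c(C=O)c(OC)c(C=O)c2O[C@@H](c2c(OC)c(C=O)c(OC)c(C=O)c2OC)[C@H]1C(C)C | intermediate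
32 | sideroxylonal B | CC(C)C[C@@H]1c2c(O)c(C=O)c(O)c(C=O)c2O[C@@H](c2c(O)c(C=O)c(O)c(C=O)c2O)[C@H]1C(C)C | target

**Step count**
Total steps: 16. Longest linear sequence: 13 (steps 4–16, from 9 and 10). Steps 1–3 form the three-step side branch to 8.

**Steps most likely to fail**

1. Step 11 (carries the label).
 - What may go wrong: proton transfer to the aryl anion before it reaches the enoate, or retro-vinylogous aldol fragmentation of the alkoxide before it meets the aryne.
 - The fallback uses known chemistry. It makes the two bonds one after the other, the second by electrophilic rather than anionic closure, and no free alkoxide is needed.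
 - It sets out from 21 and 8. Under ordinary protic aryne conditions (CsF, MeCN, rt) the neutral alcohol undergoes plain O–H insertion to the aryl ether methyl (2E,4S,5R)-5-(3,5-dimethoxyphenoxy)-4-isopropyl-5-(2,4,6-trimethoxyphenyl)pent-2-enoate F1.
 - i-Bu2AlH (CH2Cl2, −78 °C) gives the allylic alcohol (2E,4S,5R)-5-(3,5-dimethoxyphenoxy)-4-isopropyl-5-(2,4,6-trimethoxyphenyl)pent-2-en-1-ol F2. MnO2 then gives the enal (2E,4S,5R)-5-(3,5-dimethoxyphenoxy)-4-isopropyl-5-(2,4,6-trimethoxyphenyl)pent-2-enal F3.
 - A 5-benzyl-2-tert-butyl-3-methylimidazolidin-4-one·TFA salt (catalytic, enantiomer matched to the substrate bias) closes C4–C4a by iminium-catalysed intramolecular Friedel–Crafts-type conjugate addition. This is a known route from aryloxy-tethered enals to 4-substituted chromans, and it gives 2-[(2R,3S,4S)-3-isopropyl-5,7-dimethoxy-2-(2,4,6-trimethoxyphenyl)chroman-4-yl]acetaldehyde F4.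
 - Only the two equivalent ortho carbons of the aryloxy ring can reach C4, and the same half-chair preference sets C4.
 - MeMgBr gives 1-[(2R,3S,4S)-3-isopropyl-5,7-dimethoxy-2-(2,4,6-trimethoxyphenyl)chroman-4-yl]propan-2-ol F5 (both carbinol epimers). Dess–Martin oxidation gives methyl ketone 27, where the route is rejoined (27 with MeMgBr gives 28).

2. Step 15.
 - What may go wrong: Lewis-acid opening of the C2–O1 bond while ring B is still fully electron-rich, with loss of the C2 configuration. The reaction may also stall after one formyl group per ring through deactivation.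
 - The fallback replaces electrophilic formylation by halogenation and metalation. It sets out from 30.
 - NBS (slightly over 4 equiv, MeCN, 0 °C, essentially neutral) fills the four free positions. The product is (2R,3S,4S)-6,8-dibromo-2-(3,5-dibromo-2,4,6-trimethoxyphenyl)-4-isobutyl-3-isopropyl-5,7-dimethoxychroman F6.
 - Exhaustive bromine–lithium exchange (t-BuLi, THF, −78 °C; each lithium is flanked by two chelating oxygens) followed by a DMF quench returns to the route at 31.

3. Step 16.
 - What may go wrong: boron chelation between the C8 formyl group and O1 may trigger ionisation of O1–C2, leading to ring opening or C2 epimerisation. Removal of all five methyl groups may also be incomplete.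
 - The fallback replaces Lewis-acid activation of the ethers by nucleophilic dealkylation. It sets out from 31.
 - 4-MeC6H4SLi (from the thiol and n-BuLi) in HMPA/toluene at reflux removes the methyl groups by SN2 at carbon. The diformyl-stabilised phenoxides are good leaving groups, and the hindered secondary C2 is not attacked.
 - Acidification gives 32 directly, so no new compound arises (F0).

**Further compounds**
F1 | step 11 | methyl (2E,4S,5R)-5-(3,5-dimethoxyphenoxy)-4-isopropyl-5-(2,4,6-trimethoxyphenyl)pent-2-enoate | COc1cc(OC)cc(O[C@@H](c2c(OC)cc(OC)cc2OC)[C@H](/C=C/C(=O)OC)C(C)C)c1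
F2 | step 11 | (2E,4S,5R)-5-(3,5-dimethoxyphenoxy)-4-isopropyl-5-(2,4,6-trimethoxyphenyl)pent-2-en-1-ol | COc1cc(OC)cc(O[C@@H](c2c(OC)cc(OC)cc2OC)[C@H](/C=C/CO)C(C)C)c1
F3 | step 11 | (2E,4S,5R)-5-(3,5-dimethoxyphenoxy)-4-isopropyl-5-(2,4,6-trimethoxyphenyl)pent-2-enal | COc1cc(OC)cc(O[C@@H](c2c(OC)cc(OC)cc2OC)[C@H](/C=C/C=O)C(C)C)c1
F4 | step 11 | 2-[(2R,3S,4S)-3-isopropyl-5,7-dimethoxy-2-(2,4,6-trimethoxyphenyl)chroman-4-yl]acetaldehyde | O=CC[C@@H]1c2c(OC)cc(OC)cc2O[C@@H](c2c(OC)cc(OC)cc2OC)[C@H]1C(C)C
F5 | step 11 | 1-[(2R,3S,4S)-3-isopropyl-5,7-dimethoxy-2-(2,4,6-trimethoxyphenyl)chroman-4-yl]propan-2-ol (carbinol epimers) | CC(O)C[C@@H]1c2c(OC)cc(OC)cc2O[C@@H](c2c(OC)cc(OC)cc2OC)[C@H]1C(C)C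
F6 | step 15 | (2R,3S,4S)-6,8-dibromo-2-(3,5-dibromo-2,4,6-trimethoxyphenyl)-4-isobutyl-3-isopropyl-5,7-dimethoxychroman | CC(C)C[C@@H]1c2c(OC)c(Br)c(OC)c(Br)c2O[C@@H](c2c(OC)c(Br)c(OC)c(Br)c2OC)[C@H]1C(C)C
F0 | step 16 | none | none
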